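At 6.00 d the eta flask still holds 6.3% of its free monomer as a leftover, so look at how its rate fades.

| flask | free monomer | protic impurity | initiator | remark | time |
|---|---|---|---|---|---|
| eta | 0.050 M | 0.010 M | 1.2 mM | run made earlier |  |
| zeta | 0.050 M | 0.010 M | 0.60 mM | run made earlier |  |
| epsilon | 0.050 M | 0.010 M | 2.4 mM | run made earlier |  |
| north-west | 0.050 M (fed, over 4.80 d) | 0.0100 M | 1.2 mM | all but free monomer at the start; free monomer goes in evenly over 4.80 d, the run ends at 6.0 d | 6.0 d |
| east | 0.050 M | 0.0100 M | 1.2 mM | everything together in a closed stirred flask, run for 6.0 d | 6.0 d |
| north | 0.050 M | 0.0100 M | 1.2 mM | a single well-mixed tank run continuously and read at steady state, 6.0 d in it on average |  |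
| south | 0.050 M | 0.0100 M | 1.2 mM | a single well-mixed tank run continuously and read at steady state, 18.0 d in it on average |  |

| run | time / d | monomer in chains / % | over-reaction product / % | free monomer / % |
|---|---|---|---|---|
| eta | 0.833 | 47.7 | 2.9 | 29.3 |
| eta | 2.00 | 55.8 | 10.7 | 13.3 |
| eta | 4.00 | 49.4 | 23.5 | 6.8 |
| eta | 6.00 | 39.9 | 34.3 | 6.3 |
| zeta | 1.67 | 47.0 | 6.2 | 26.0 |
| zeta | 4.00 | 44.9 | 19.8 | 15.6 |
| zeta | 5.00 | 40.7 | 25.0 | 14.2 |
| zeta | 8.00 | 29.2 | 37.1 | 12.8 |
| epsilon | 0.625 | 52.4 | 2.4 | 25.1 |
| epsilon | 1.25 | 62.6 | 7.2 | 10.3 |
| epsilon | 3.00 | 57.8 | 19.7 | 1.8 |
| epsilon | 8.00 | 32.8 | 46.3 | 1.3 |

(each reading ± 0.3 percentage points)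

- the stated concentrations are those of everything mixed, before any reaction; amounts are the same in each set-up
- the numbers in the tables scatter with a standard deviation of 0.3 percentage points
- the feed brings no volume worth counting
- the earlier runs were made in a closed, stirred flask

* order of the set-ups by the share of monomer in chains in all that became monomer in chains or over-reaction product, at the outlet or at the end, highest first (north-west / east / north / south)
* share of monomer in chains in all that became monomer in chains or over-reaction product, at the outlet or at the end, north-west
* share of monomer in chains in all that became monomer in chains or over-reaction product, at the outlet or at the end, east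
* share of monomer in chains in all that became monomer in chains or over-reaction product, at the outlet or at the end, north
* share of monomer in chains in all that became monomer in chains or over-reaction product, at the outlet or at the end, south

Take as your measure the turnovers per day, the natural-log fall of free monomer per day. In eta they run at 0.677 /d between the first two readings and 0.335 /d between the next two, so the rate falls to about half. From 2.00 d to the end 0.747 turnovers remain. Over-reaction doesn't fade like this: it reads 0.129 /d per unit of monomer in chains early in eta, 0.121 /d late in eta, and 0.115 /d late in zeta.

So carry the over-reaction count 0.435: this rate times the days of holding per chain left at the end. The share in chains is then one over one plus the count. In a tank the holding days are the residence time, so south counts 2.18 and gives 31.4%, while north gives 57.9%. In north-west I let chains climb evenly through the feed, then level off as the turnovers fade. That is 2.40 d of holding for the feed plus 1.20 d after it, which gives the count above and a share of 69.7%. East reads 53.8% straight from eta.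

The forecast gives north-west > north > east > south, with 73%, 53.8%, 58.1% and 31.6% in the order north-west, east, north, south, a north-west higher than mine, and says: “Chains formed late have little time to over-react.”

The flasks give north-west > north > east > south, with 69.0%, 54.0%, 58.2% and 31.7% in that same order of north-west, east, north, south.

    monomer in chains → over-reaction product (k = 8.32 × 10⁻⁵ /min)
    free monomer + initiating radical → growing radical + monomer in chains (k = 2.35 × 10⁵ /M/min)
    protic impurity + free monomer → quenched substrate (k = 0.253 /M/min)
    initiator → 2 initiating radical (k = 7.54 × 10⁻⁴ /min)
    2 growing radical → dead chain (k = 2.00 × 10⁶ /M/s)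
    free monomer + growing radical → monomer in chains + growing radical, rate k6*[growing radical]*[free monomer] (k = 10800 /M/min)

In north-west the protic impurity quenched free monomer first, with half of that turnover up to the end done by 1.09 d, and chain-making reached the same mark later, by 3.07 d, while initiator sank to 0.545% of its charge at 4.80 d. Free monomer stood at 50.6% then and at 46% at the end, and the count read back from the north-west share is 0.449. The same flask as north-west but with 0.0048 M of initiator counts 0.504 by its share and ends with 33.7% of the charge in chains.

(The runs were computed with made-up constants; scatter was added.)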